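**Retrosynthetic overview**

1. Target 23 ⇐ tert-butyl ester 22 ⇐ right-half acid 13 + left-half spiro-oxirane 21 (made in the flask from chlorohydrin lactone 20); the ester C–O bond comes from carboxylate opening of the oxirane CH2.
2. Left half: 20 ⇐ hydroxy acid 19 (lactonisation, oxepinone ring closed last) ⇐ cis-dialdehyde 17 (olefination of one CHO, oxidation of the other) ⇐ cyclobutene 16.
3. Key disconnection: both ring-fusion C–C bonds (C9a–C1 and C5a–C5 of the benzoxepinone) are made at once by a triplet-biradical [2+2] photocycloaddition of acetylene 14 to (S)-cryptone 4, cis to each other and trans to isopropyl.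
4. Right half: 13 ⇐ enyne diol 10 (hydrostannation, tin–lithium exchange, CO2) ⇐ vinyl oxirane 9 (SN2′ hydride delivery sets the cis isopropyl/side-chain pair) ⇐ 3-alkynyl enone 8 ⇐ 4 + propargyl unit 5.
5. Ring order: cyclohexenone 4 (organocatalytic Robinson annulation of 1 and 2), then a temporary cyclobutene, then the seven-membered lactone; the right-half ring is 4 itself.

Assumption: (S)-α,α-diphenylprolinol trimethylsilyl ether gives the (S)-Michael adduct 3 (enamine attacked on the face remote from the diphenyl(silyloxy)methyl group); if the sense is opposite, the mirror-image catalyst is used and nothing else changes.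

**Route**

Step 1
Reactants: 1 3-methylbutanal (isovaleraldehyde); 2 but-3-en-2-one (methyl vinyl ketone)
Product: 4 (4S)-4-isopropylcyclohex-2-en-1-one, via keto aldehyde 3 (not isolated)
Conditions: (S)-α,α-diphenylprolinol trimethylsilyl ether (5 mol%), ethyl 3,4-dihydroxybenzoate (20 mol%), neat, 4 °C; then LiOH (10 mol%), iPrOH, 25 °C
Reagents that add atoms: none
Why: Enamine Michael addition of 1 to 2 under diarylprolinol silyl ether control sets the isopropyl-bearing centre as S in 3, and intramolecular aldol condensation (organocatalytic Robinson annulation) closes the cyclohexenone without touching that centre, which is γ to the ketone.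

Step 2
Reactants: 4 (4S)-4-isopropylcyclohex-2-en-1-one; 5 trimethyl(prop-2-yn-1-yloxy)silane
Product: 8 (4S)-3-(3-hydroxyprop-1-yn-1-yl)-4-isopropylcyclohex-2-en-1-one, via silyl enol ether 6 (not isolated), via silyl ether enynone 7 (not isolated)
Conditions: nBuLi, THF, −78 °C; ZnBr2; then 4, Me3SiOTf, −40 °C; then Pd(OAc)2, MeCN, 25 °C; then 1 M HCl
Reagents that add atoms: none
Why: Silyl-triflate-promoted conjugate addition of the alkynylzinc reagent gives enol ether 6 regiospecifically and Saegusa–Ito dehydrogenation with Pd(OAc)2 restores the C2=C3 double bond, so the C3 centre of 6 is erased on purpose while C4 (S) is untouched, and acid work-up removes the O-silyl group.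

Step 3
Reactants: 8 (4S)-3-(3-hydroxyprop-1-yn-1-yl)-4-isopropylcyclohex-2-en-1-one
Product: 9 3-[(3R,6S)-6-isopropyl-1-oxaspiro[2.5]oct-4-en-5-yl]prop-2-yn-1-ol
Conditions: Me3SI (2.5 equiv), nBuLi (2.4 equiv), THF, −10 to 0 °C
Reagents that add atoms: trimethylsulfonium iodide, C[S+](C)C.[I-]
Why: Corey–Chaykovsky epoxidation, in which dimethylsulfonium methylide adds irreversibly 1,2 to the enone carbonyl along the pseudoaxial trajectory, puts the new CH2 cis and the oxirane oxygen trans to the pseudoequatorial isopropyl group (spiro centre R, d.r. expected about 4–5:1, minor epimer removed by chromatography).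

Step 4
Reactants: 9 3-[(3R,6S)-6-isopropyl-1-oxaspiro[2.5]oct-4-en-5-yl]prop-2-yn-1-ol
Product: 10 3-[(1R,6S)-3-(hydroxymethyl)-6-isopropylcyclohex-2-en-1-yl]prop-2-yn-1-ol
Conditions: iBu2AlH (3.5 equiv), CH2Cl2, −78 to −20 °C; aq. potassium sodium tartrate (KNaC4H4O6)
Reagents that add atoms: none
Why: SN2′ (1,4) reduction of a vinyl oxirane, in which the alane bound to the oxirane oxygen delivers hydride through a six-membered transition state to the alkene terminus on the face of the departing C–O bond and anti to isopropyl, sets C1 (R) with the alkynyl chain cis to isopropyl and moves the double bond to the carbon that now carries CH2OH.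

Step 5
Reactants: 10 3-[(1R,6S)-3-(hydroxymethyl)-6-isopropylcyclohex-2-en-1-yl]prop-2-yn-1-ol
Product: 11 (2E)-3-[(1R,6S)-3-(hydroxymethyl)-6-isopropylcyclohex-2-en-1-yl]-2-(tributylstannyl)prop-2-en-1-ol
Conditions: Bu3SnH, PdCl2(PPh3)2 (2 mol%), THF, 0 °C
Reagents that add atoms: tributyltin hydride, CCCC[SnH](CCCC)CCCC
Why: Palladium-catalysed syn-hydrostannation of a propargylic alcohol places tin on the alkyne carbon next to CH2OH (oxygen-proximal and less hindered than the carbon on the secondary ring position) and hydrogen cis to it, so the ring ends up trans to tin; no stereocentre is touched.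

Step 6
Reactants: 11 (2E)-3-[(1R,6S)-3-(hydroxymethyl)-6-isopropylcyclohex-2-en-1-yl]-2-(tributylstannyl)prop-2-en-1-ol
Product: 13 (2E)-2-(hydroxymethyl)-3-[(1R,6S)-3-(hydroxymethyl)-6-isopropylcyclohex-2-en-1-yl]prop-2-enoic acid, via alkenyllithium 12 (not isolated)
Conditions: MeLi (4 equiv), THF, −78 to −40 °C; then CO2; then 1 M HCl
Reagents that add atoms: carbon dioxide, O=C=O
Why: Tin–lithium exchange proceeds with retention of alkene geometry to the 2-lithioallyl alkoxide 12, whose carboxylation, also with retention, gives the acid with CO2H trans and CH2OH cis to the ring.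

Step 7
Reactants: 4 (4S)-4-isopropylcyclohex-2-en-1-one; 14 ethyne (acetylene)
Product: 15 (1S,5S,6S)-5-isopropylbicyclo[4.2.0]oct-7-en-2-one
Conditions: hν (Pyrex, λ > 300 nm), acetylene-saturated CH2Cl2, −70 °C
Reagents that add atoms: none
Why: Enone–alkyne [2+2] photocycloaddition, in which the triplet enone bonds through C3 to acetylene on the face anti to the C4 isopropyl group to give a triplet 1,4-biradical that closes by radical recombination at C2 after spin inversion, forms both C–C bonds in one radical step as a necessarily cis-fused cyclobutene trans to isopropyl (1S,6S).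

Step 8
Reactants: 15 (1S,5S,6S)-5-isopropylbicyclo[4.2.0]oct-7-en-2-one
Product: 16 (1S,2R,5S,6S)-2-(chloromethyl)-5-isopropylbicyclo[4.2.0]oct-7-en-2-ol
Conditions: ICH2Cl, MeLi·LiBr, THF, −78 °C; then AcOH, −78 °C
Reagents that add atoms: chloroiodomethane, ClCI
Why: Barbier-type addition of chloromethyllithium (a lithium carbenoid) to the ketone from the convex face of the cis-fused bicycle, anti to the cyclobutene carbon on C1, gives the tertiary alcohol with OH cis to that carbon (C2 R), and the cold acidic quench stops the chlorohydrin from closing to the oxirane.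

Step 9
Reactants: 16 (1S,2R,5S,6S)-2-(chloromethyl)-5-isopropylbicyclo[4.2.0]oct-7-en-2-ol
Product: 17 (1S,2S,3R,6S)-3-(chloromethyl)-3-hydroxy-6-isopropylcyclohexane-1,2-dicarbaldehyde
Conditions: O3, pyridine (3 equiv), CH2Cl2, −78 °C
Reagents that add atoms: ozone, [O-][O+]=O
Why: Ozonolysis of the strained cyclobutene in the presence of pyridine, which decomposes the carbonyl oxide directly to the carbonyl, gives the cis-1,2-dialdehyde without a reductive work-up and under neutral, non-enolising conditions, so no stereocentre is disturbed.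

Step 10
Reactants: 17 (1S,2S,3R,6S)-3-(chloromethyl)-3-hydroxy-6-isopropylcyclohexane-1,2-dicarbaldehyde
Product: 18 tert-butyl (2E)-3-[(1R,2S,3R,6S)-3-(chloromethyl)-2-formyl-3-hydroxy-6-isopropylcyclohexyl]-2-(hydroxymethyl)prop-2-enoate
Conditions: tert-butyl 2-(diethoxyphosphoryl)prop-2-enoate, K2CO3, THF/H2O (10:1), 0 °C
Reagents that add atoms: tert-butyl 2-(diethoxyphosphoryl)prop-2-enoate, C=C(C(=O)OC(C)(C)C)P(=O)(OCC)OCC; water, O
Why: Tandem oxa-Michael/Horner–Wadsworth–Emmons olefination, in which hydroxide adds to the phosphonoacrylate to give the 2-(hydroxymethyl)phosphonoacetate anion that olefinates the less hindered aldehyde (the one remote from the quaternary carbinol) with the usual E preference of α-substituted phosphonoacetates, puts the ester trans and CH2OH cis to the ring.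

Step 11
Reactants: 18 tert-butyl (2E)-3-[(1R,2S,3R,6S)-3-(chloromethyl)-2-formyl-3-hydroxy-6-isopropylcyclohexyl]-2-(hydroxymethyl)prop-2-enoate
Product: 19 (1S,2R,5S,6R)-6-[(1E)-3-tert-butoxy-2-(hydroxymethyl)-3-oxoprop-1-en-1-yl]-2-(chloromethyl)-2-hydroxy-5-isopropylcyclohexane-1-carboxylic acid
Conditions: NaClO2, NaH2PO4, 2-methylbut-2-ene, tBuOH/H2O, 0 °C
Reagents that add atoms: sodium chlorite, [Na+].[O-]Cl=O
Why: Pinnick oxidation converts the remaining aldehyde to the acid under buffered, non-epimerising conditions that leave the allylic alcohol, the chlorohydrin and the acrylate alone.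

Step 12
Reactants: 19 (1S,2R,5S,6R)-6-[(1E)-3-tert-butoxy-2-(hydroxymethyl)-3-oxoprop-1-en-1-yl]-2-(chloromethyl)-2-hydroxy-5-isopropylcyclohexane-1-carboxylic acid
Product: 20 tert-butyl (5aR,6S,9R,9aS)-9-(chloromethyl)-9-hydroxy-6-isopropyl-1-oxo-1,3,5a,6,7,8,9,9a-octahydro-2-benzoxepine-4-carboxylate
Conditions: 2-chloro-1-methylpyridinium iodide, Et3N, CH2Cl2 (0.002 M), 40 °C
Reagents that add atoms: none
Why: Mukaiyama lactonisation under high dilution closes the seven-membered lactone on the primary allylic alcohol (far more nucleophilic than the tertiary alcohol), which is possible because acid and side chain are cis, and the absence of a nucleophilic catalyst prevents SN2′ isomerisation of the allylic ester.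

Step 13
Reactants: 20 tert-butyl (5aR,6S,9R,9aS)-9-(chloromethyl)-9-hydroxy-6-isopropyl-1-oxo-1,3,5a,6,7,8,9,9a-octahydro-2-benzoxepine-4-carboxylate; 13 (2E)-2-(hydroxymethyl)-3-[(1R,6S)-3-(hydroxymethyl)-6-isopropylcyclohex-2-en-1-yl]prop-2-enoic acid
Product: 22 tert-butyl (5aR,6S,9R,9aS)-9-hydroxy-9-[({(2E)-2-(hydroxymethyl)-3-[(1R,6S)-3-(hydroxymethyl)-6-isopropylcyclohex-2-en-1-yl]prop-2-enoyl}oxy)methyl]-6-isopropyl-1-oxo-1,3,5a,6,7,8,9,9a-octahydro-2-benzoxepine-4-carboxylate, via spiro-oxirane 21 (not isolated)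
Conditions: Cs2CO3 (1.1 equiv), DMF, 25 °C; then 13 (1.3 equiv), 60 °C
Reagents that add atoms: none
Why: Williamson closure of the chlorohydrin gives spiro-oxirane 21, whose unhindered CH2 terminus is opened by the caesium carboxylate of 13 (SN2 opening of a terminal epoxide by a carboxylate) to give the primary ester, with the C9–O bond never broken so the tertiary carbinol keeps its configuration, and the carboxylate outcompetes the two free alcohols of 13.

Step 14
Reactants: 22 tert-butyl ester of the target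
Product: 23 (5aR,6S,9R,9aS)-9-hydroxy-9-[({(2E)-2-(hydroxymethyl)-3-[(1R,6S)-3-(hydroxymethyl)-6-isopropylcyclohex-2-en-1-yl]prop-2-enoyl}oxy)methyl]-6-isopropyl-1-oxo-1,3,5a,6,7,8,9,9a-octahydro-2-benzoxepine-4-carboxylic acid
Conditions: CF3CO2H/CH2Cl2 (1:4), 0 °C; NaHCO3 work-up
Reagents that add atoms: none
Why: Acidolysis of the tert-butyl ester (E1 loss of isobutene) frees the acid, while the lactone, the acrylate ester and the tertiary β-hydroxy lactone (ionisation at C9 is disfavoured by the adjacent acyloxymethyl and carbonyl groups) survive at 0 °C.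

**Compound list**

1 | 3-methylbutanal | CC(C)CC=O | starting material
2 | but-3-en-2-one | CC(=O)C=C | starting material
3 | (2S)-2-isopropyl-5-oxohexanal | CC(C)[C@@H](C=O)CCC(C)=O | intermediate
4 | (4S)-4-isopropylcyclohex-2-en-1-one, (S)-cryptone | CC(C)[C@@H]1CCC(=O)C=C1 | intermediate
5 | trimethyl(prop-2-yn-1-yloxy)silane | C#CCO[Si](C)(C)C | starting material
6 | trimethyl({(3S,4S)-4-isopropyl-3-[3-(trimethylsilyloxy)prop-1-yn-1-yl]cyclohex-1-en-1-yl}oxy)silane (3,4-trans) | CC(C)[C@@H]1CCC(O[Si](C)(C)C)=C[C@H]1C#CCO[Si](C)(C)C | intermediate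
7 | (4S)-4-isopropyl-3-[3-(trimethylsilyloxy)prop-1-yn-1-yl]cyclohex-2-en-1-one | CC(C)[C@@H]1CCC(=O)C=C1C#CCO[Si](C)(C)C | intermediate
8 | (4S)-3-(3-hydroxyprop-1-yn-1-yl)-4-isopropylcyclohex-2-en-1-one | CC(C)[C@@H]1CCC(=O)C=C1C#CCO | intermediate
9 | 3-[(3R,6S)-6-isopropyl-1-oxaspiro[2.5]oct-4-en-5-yl]prop-2-yn-1-ol (oxirane O trans to isopropyl) | CC(C)[C@@H]1CC[C@]2(CO2)C=C1C#CCO | intermediate
10 | 3-[(1R,6S)-3-(hydroxymethyl)-6-isopropylcyclohex-2-en-1-yl]prop-2-yn-1-ol (1,6-cis) | OCC#C[C@H]1C=C(CO)CC[C@H]1C(C)C | intermediate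
11 | (2E)-3-[(1R,6S)-3-(hydroxymethyl)-6-isopropylcyclohex-2-en-1-yl]-2-(tributylstannyl)prop-2-en-1-ol | OC/C(=C\[C@H]1C=C(CO)CC[C@H]1C(C)C)[Sn](CCCC)(CCCC)CCCC | intermediate
12 | trilithium species: 2-lithio alkenyl dialkoxide from 11 (Li in place of Sn, both OH as OLi) | [Li]OC/C([Li])=C\[C@H]1C=C(CO[Li])CC[C@H]1C(C)C | intermediate
13 | (2E)-2-(hydroxymethyl)-3-[(1R,6S)-3-(hydroxymethyl)-6-isopropylcyclohex-2-en-1-yl]prop-2-enoic acid | OC(=O)/C(=C/[C@H]1C=C(CO)CC[C@H]1C(C)C)CO | intermediate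
14 | ethyne | C#C | starting material
15 | (1S,5S,6S)-5-isopropylbicyclo[4.2.0]oct-7-en-2-one | CC(C)[C@@H]1CCC(=O)[C@H]2C=C[C@@H]12 | intermediate
16 | (1S,2R,5S,6S)-2-(chloromethyl)-5-isopropylbicyclo[4.2.0]oct-7-en-2-ol | CC(C)[C@@H]1CC[C@](O)(CCl)[C@H]2C=C[C@@H]12 | intermediate
17 | (1S,2S,3R,6S)-3-(chloromethyl)-3-hydroxy-6-isopropylcyclohexane-1,2-dicarbaldehyde | CC(C)[C@@H]1CC[C@](O)(CCl)[C@@H](C=O)[C@H]1C=O | intermediate
18 | tert-butyl (2E)-3-[(1R,2S,3R,6S)-3-(chloromethyl)-2-formyl-3-hydroxy-6-isopropylcyclohexyl]-2-(hydroxymethyl)prop-2-enoate | CC(C)[C@@H]1CC[C@](O)(CCl)[C@@H](C=O)[C@H]1/C=C(\CO)C(=O)OC(C)(C)C | intermediate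
19 | (1S,2R,5S,6R)-6-[(1E)-3-tert-butoxy-2-(hydroxymethyl)-3-oxoprop-1-en-1-yl]-2-(chloromethyl)-2-hydroxy-5-isopropylcyclohexane-1-carboxylic acid | CC(C)[C@@H]1CC[C@](O)(CCl)[C@@H](C(=O)O)[C@H]1/C=C(\CO)C(=O)OC(C)(C)C | intermediate
20 | tert-butyl (5aR,6S,9R,9aS)-9-(chloromethyl)-9-hydroxy-6-isopropyl-1-oxo-1,3,5a,6,7,8,9,9a-octahydro-2-benzoxepine-4-carboxylate | CC(C)[C@@H]1CC[C@](O)(CCl)[C@H]2C(=O)OCC(C(=O)OC(C)(C)C)=C[C@@H]12 | intermediate
21 | tert-butyl (5aR,6S,9R,9aS)-6-isopropyl-1-oxo-1,3,5a,6,7,8-hexahydro-9aH-spiro[2-benzoxepine-9,2'-oxirane]-4-carboxylate (oxirane O cis to the lactone carbonyl) | CC(C)[C@@H]1CC[C@]3(CO3)[C@H]2C(=O)OCC(C(=O)OC(C)(C)C)=C[C@@H]12 | intermediate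
22 | tert-butyl (5aR,6S,9R,9aS)-9-hydroxy-9-[({(2E)-2-(hydroxymethyl)-3-[(1R,6S)-3-(hydroxymethyl)-6-isopropylcyclohex-2-en-1-yl]prop-2-enoyl}oxy)methyl]-6-isopropyl-1-oxo-1,3,5a,6,7,8,9,9a-octahydro-2-benzoxepine-4-carboxylate | CC(C)[C@@H]1CC[C@](O)(COC(=O)/C(=C/[C@H]2C=C(CO)CC[C@H]2C(C)C)CO)[C@H]2C(=O)OCC(C(=O)OC(C)(C)C)=C[C@@H]12 | intermediate
23 | (5aR,6S,9R,9aS)-9-hydroxy-9-[({(2E)-2-(hydroxymethyl)-3-[(1R,6S)-3-(hydroxymethyl)-6-isopropylcyclohex-2-en-1-yl]prop-2-enoyl}oxy)methyl]-6-isopropyl-1-oxo-1,3,5a,6,7,8,9,9a-octahydro-2-benzoxepine-4-carboxylic acid | CC(C)[C@@H]1CC[C@](O)(COC(=O)/C(=C/[C@H]2C=C(CO)CC[C@H]2C(C)C)CO)[C@H]2C(=O)OCC(C(=O)O)=C[C@@H]12 | target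

**Step count and risks**

Total step count: 14. Longest linear sequence: 9 steps (1, 7, 8, 9, 10, 11, 12, 13, 14).

The three steps most likely to fail:

Step 4 (SN2′ hydride opening of 9). The alane may open the oxirane directly (1,2), or the internal delivery may not be cleanly syn; its outcome also inherits the diastereomer ratio of step 3. Fallback: set out from 4 and 5 and make the C1–alkynyl bond last instead of the C1–H bond. Dimethylsulfonium methylide (Me3SI, nBuLi, THF) on 4 gives (3R,6S)-6-isopropyl-1-oxaspiro[2.5]oct-4-ene F1. Separately, 5 is lithiated and quenched with Bu3SnCl to give tributyl[3-(trimethylsilyloxy)prop-1-yn-1-yl]stannane F2. F1 and F2 are coupled with Pd2(dba)3/PPh3 in wet DMF: zerovalent palladium opens the vinyl oxirane anti to its C–O bond and hands the alkynyl group over from the metal face, that is, cis to isopropyl, giving trimethyl({3-[(1R,6S)-3-(hydroxymethyl)-6-isopropylcyclohex-2-en-1-yl]prop-2-yn-1-yl}oxy)silane F3. Work-up with 1 M HCl removes the silyl group and the route is rejoined at 10.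

Step 10 (olefination of dialdehyde 17). The basic medium can epimerise either formyl-bearing carbon, trigger retro-aldol cleavage of the β-hydroxy aldehyde, or fail to discriminate the two aldehydes. Fallback: set out from 17 and use a neutral Wittig reagent. tert-Butyl (triphenyl-λ5-phosphanylidene)acetate is alkylated with chloromethyl 4-methoxybenzyl ether and deprotonated to tert-butyl 3-[(4-methoxyphenyl)methoxy]-2-(triphenyl-λ5-phosphanylidene)propanoate F4. F4 reacts with 17 in toluene at 25 °C, at the less hindered aldehyde only, to give tert-butyl (2E)-3-[(1R,2S,3R,6S)-3-(chloromethyl)-2-formyl-3-hydroxy-6-isopropylcyclohexyl]-2-{[(4-methoxyphenyl)methoxy]methyl}prop-2-enoate F5. Pinnick oxidation (as in step 11) gives (1S,2R,5S,6R)-6-[(1E)-3-tert-butoxy-2-{[(4-methoxyphenyl)methoxy]methyl}-3-oxoprop-1-en-1-yl]-2-(chloromethyl)-2-hydroxy-5-isopropylcyclohexane-1-carboxylic acid F6. DDQ in CH2Cl2/pH 7 buffer removes the 4-methoxybenzyl group and the route is rejoined at 19.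

Step 13 (union by oxirane opening). The carboxylate must attack a CH2 next to a quaternary carbon while the β,γ-epoxy lactone can eliminate and the allylic lactone can suffer SN2′ attack. Fallback: set out from 20 and 13 and acylate a primary alcohol instead. Compound 20 with HCO2Cs and Cs2CO3 in DMF (through 21) gives tert-butyl (5aR,6S,9R,9aS)-9-[(formyloxy)methyl]-9-hydroxy-6-isopropyl-1-oxo-1,3,5a,6,7,8,9,9a-octahydro-2-benzoxepine-4-carboxylate F7. Methanolysis with NaHCO3/MeOH gives tert-butyl (5aR,6S,9R,9aS)-9-hydroxy-9-(hydroxymethyl)-6-isopropyl-1-oxo-1,3,5a,6,7,8,9,9a-octahydro-2-benzoxepine-4-carboxylate F8, whose CH2OH is anti to the lactone carbonyl and cannot translactonise. Acid 13 is silylated on both alcohols (Et3SiCl, imidazole; the silyl ester falls off on aqueous work-up) to (2E)-3-[(1R,6S)-6-isopropyl-3-{[(triethylsilyl)oxy]methyl}cyclohex-2-en-1-yl]-2-{[(triethylsilyl)oxy]methyl}prop-2-enoic acid F9. F8 and F9 are joined with 2-methyl-6-nitrobenzoic anhydride, Et3N and catalytic 4-(dimethylamino)pyridine at the primary alcohol to give tert-butyl (5aR,6S,9R,9aS)-9-hydroxy-6-isopropyl-1-oxo-9-{[((2E)-3-[(1R,6S)-6-isopropyl-3-{[(triethylsilyl)oxy]methyl}cyclohex-2-en-1-yl]-2-{[(triethylsilyl)oxy]methyl}prop-2-enoyl)oxy]methyl}-1,3,5a,6,7,8,9,9a-octahydro-2-benzoxepine-4-carboxylate F10. Wet CF3CO2H/CH2Cl2 removes both silyl ethers and the tert-butyl ester, and the route is rejoined at 23.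

Further compounds
F1 | step 4 | (3R,6S)-6-isopropyl-1-oxaspiro[2.5]oct-4-ene | CC(C)[C@@H]1CC[C@]2(CO2)C=C1
F2 | step 4 | tributyl[3-(trimethylsilyloxy)prop-1-yn-1-yl]stannane | CCCC[Sn](CCCC)(CCCC)C#CCO[Si](C)(C)C
F3 | step 4 | trimethyl({3-[(1R,6S)-3-(hydroxymethyl)-6-isopropylcyclohex-2-en-1-yl]prop-2-yn-1-yl}oxy)silane | C[Si](C)(C)OCC#C[C@H]1C=C(CO)CC[C@H]1C(C)C
F4 | step 10 | tert-butyl 3-[(4-methoxyphenyl)methoxy]-2-(triphenyl-λ5-phosphanylidene)propanoate | COc1ccc(COCC(C(=O)OC(C)(C)C)=P(c2ccccc2)(c2ccccc2)c2ccccc2)cc1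
F5 | step 10 | tert-butyl (2E)-3-[(1R,2S,3R,6S)-3-(chloromethyl)-2-formyl-3-hydroxy-6-isopropylcyclohexyl]-2-{[(4-methoxyphenyl)methoxy]methyl}prop-2-enoate | CC(C)[C@@H]1CC[C@](O)(CCl)[C@@H](C=O)[C@H]1/C=C(\COCc1ccc(OC)cc1)C(=O)OC(C)(C)C
F6 | step 10 | (1S,2R,5S,6R)-6-[(1E)-3-tert-butoxy-2-{[(4-methoxyphenyl)methoxy]methyl}-3-oxoprop-1-en-1-yl]-2-(chloromethyl)-2-hydroxy-5-isopropylcyclohexane-1-carboxylic acid | CC(C)[C@@H]1CC[C@](O)(CCl)[C@@H](C(=O)O)[C@H]1/C=C(\COCc1ccc(OC)cc1)C(=O)OC(C)(C)C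
F7 | step 13 | tert-butyl (5aR,6S,9R,9aS)-9-[(formyloxy)methyl]-9-hydroxy-6-isopropyl-1-oxo-1,3,5a,6,7,8,9,9a-octahydro-2-benzoxepine-4-carboxylate | CC(C)[C@@H]1CC[C@](O)(COC=O)[C@H]2C(=O)OCC(C(=O)OC(C)(C)C)=C[C@@H]12
F8 | step 13 | tert-butyl (5aR,6S,9R,9aS)-9-hydroxy-9-(hydroxymethyl)-6-isopropyl-1-oxo-1,3,5a,6,7,8,9,9a-octahydro-2-benzoxepine-4-carboxylate | CC(C)[C@@H]1CC[C@](O)(CO)[C@H]2C(=O)OCC(C(=O)OC(C)(C)C)=C[C@@H]12
F9 | step 13 | (2E)-3-[(1R,6S)-6-isopropyl-3-{[(triethylsilyl)oxy]methyl}cyclohex-2-en-1-yl]-2-{[(triethylsilyl)oxy]methyl}prop-2-enoic acid | OC(=O)/C(=C/[C@H]1C=C(CO[Si](CC)(CC)CC)CC[C@H]1C(C)C)CO[Si](CC)(CC)CC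
F10 | step 13 | tert-butyl (5aR,6S,9R,9aS)-9-hydroxy-6-isopropyl-1-oxo-9-{[((2E)-3-[(1R,6S)-6-isopropyl-3-{[(triethylsilyl)oxy]methyl}cyclohex-2-en-1-yl]-2-{[(triethylsilyl)oxy]methyl}prop-2-enoyl)oxy]methyl}-1,3,5a,6,7,8,9,9a-octahydro-2-benzoxepine-4-carboxylate | CC(C)[C@@H]1CC[C@](O)(COC(=O)/C(=C/[C@H]2C=C(CO[Si](CC)(CC)CC)CC[C@H]2C(C)C)CO[Si](CC)(CC)CC)[C@H]2C(=O)OCC(C(=O)OC(C)(C)C)=C[C@@H]12
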